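## Structural features

The target is a methylhydroquinone joined through benzylic C1' to an oxidised diterpenoid chain (C1'–C15', with C20' the acetoxymethyl carbon on C3'). C4' is a ketal carbon whose oxygens O(a) (to C9') and O(b) (to C7') build a 2,8-dioxabicyclo[3.2.1]octane: an oxepane C4'–C5'–C6'–C7'–C8'–C9'–O(a), a tetrahydrofuran C4'–C5'–C6'–C7'–O(b) and a 1,3-dioxane sharing these atoms. The configurations are 2'R,3'S,4'R,7'R,9'S and 10'E. C2', C3' and C4' are contiguous and C3' and C4' are both fully substituted, while C7' and C9' are 1,3-related across C8', with the dienyl chain on C9' equatorial on the dioxane chair. O(a) sits on an allylic carbon (C9') whose ionisation would give a well-stabilised allyl cation, so strong acid is excluded. The two acetates flank a free tertiary alcohol (acyl migration, base lability), the hydroquinone is oxidation-sensitive, and the two trisubstituted alkenes rule out ozonolysis, hydrogenation, unselective dihydroxylation and late-metal metathesis. The real difficulty is the C3'–C4' junction of two oxygen-laden quaternary carbons and the control of C2'/C3' beside it, too far from C7'/C9' for relay of configuration along the chain. The key step uses the fact that C4' is at the carboxyl oxidation level and bonded to O(a): the oxepane can be opened in thought to a C9' ester whose carbonyl carbon is C4', with C5' as an alkene terminus and O(b) as a transannular nucleophile.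

## Logic of the disconnections

24 ⇒ 22 (through 23): the two phenolic O–H bonds are traced to O–CH3 bonds. The hydroquinone is thereby masked through every oxidative and organometallic step. The forward step needs an oxidative demethylation that is fast at 0 °C, so that alkenes, acetates and ketal survive, followed by reduction in the work-up.

22 ⇒ 21 ⇒ 20: the acetyl–O2' bond and then the C20'–OAc bond are cut. Both acetates and the tertiary alcohol thus derive from one oxirane and one secondary alcohol. The forward steps need acetate to attack only the CH2 terminus and the hindered tertiary hydroxyl to stay unacylated.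

20 ⇒ 19: the C3'–O and C20'–O bonds of the oxirane are cut. C3' becomes an sp2 carbon and its configuration is derived from C2'. The forward step must touch only the allylic alkene and deliver oxygen erythro to the C2' hydroxyl.

19 ⇒ 15 + 18: the C2'–C3' bond is cut. This is the convergent cut that separates the arene from the bicycle and turns C3' into a triflate-bearing alkene carbon. The forward step needs a non-basic C–C coupling with an enolisable aldehyde and ligand control at C2'.

18 ⇒ 17 ⇒ 16: the C1'–C2' bond is cut (one-carbon homologation of an aryl aldehyde). The forward steps must release a self-condensation-prone arylacetaldehyde only just before use.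

15 ⇒ 14 ⇒ 13 ⇒ 12: no skeletal bond is cut; the O–S bond, the C3' oxidation level and the O–Si bond are adjusted. The lactate-derived carbinol becomes the handle for C3'=C20'. The ketone 14 can enolise only toward its methyl group, so the triflate forms in one direction.

12 ⇒ 10 (through 11): the C4'–O(b) bond and the C4'–C5' bond are cut. The bicycle collapses to an acyclic ester in which the ketal carbon is a carboxyl carbon and C5' is a terminal alkene. The forward step needs an alkylidene that picks the monosubstituted alkene, olefinates a hindered ester and leaves a cyclic enol ether that a weak acid can close. The C7' oxygen is carried as the trimethylsilyl ether in place of triethylsilyl so that it is unmasked by the weak acid that spares the allylic C9'–O bond and the other silyl ether.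

10 ⇒ 9 ⇒ 5 + 8: the O7'–Si bond and the acyl C4'–O(a) bond are cut. Two halves of similar size are joined by acylation. The forward step must acylate the secondary allylic hydroxyl in the presence of the tertiary one.

8 ⇒ 7 ⇒ 6: O–Si and ester C–O bonds only; the acid comes from the chiral pool in two routine steps.

5 ⇒ 4: the C6'–C7' bond is cut. The tertiary carbinol comes from a methyl ketone and an allyl nucleophile. The forward step must give the 1,3-anti diol through a chelate and avoid base, because 4 dehydrates and retro-aldolises readily.

4 ⇒ 1 + 2 (through 3): the C8'–C9' bond is cut (acetone aldol). The forward step must select the Si face of the enal and unmask the ketone under very mild acid.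

## Other disconnections considered

Alternative 1: The C2'–O and C3'–O bonds are cut together, so that the tertiary alcohol and the C2' acetate derive from epoxy alcohol A2, itself made from the (Z)-trisubstituted allylic alcohol A1 (C20' hydroxyl, C2'=C3') carrying the finished bicycle and arene.
- Forward key step: Ti(OiPr)4, L-(+)-diethyl tartrate (the antipode that the empirical face rule assigns to A2) and t-BuOOH should epoxidise only the allylic alkene. Acetate would then open the oxirane at C2' with inversion, and the primary hydroxyl would be acetylated.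
- In its favour: one reagent-controlled step sets C2' and C3' together, independent of the distant centres. On this point it is better than the chosen plan, which needs a ligand-controlled coupling and then a substrate-directed epoxidation. Chemoselectivity over the isolated alkenes is equal.
- Against it: A1 needs C4' and C1', the two largest groups, cis across the alkene. Enolisation of a ketone derived from 14 would favour the opposite geometry, so A1 has no short stereoselective access. Acetate must also attack a secondary carbon next to a quaternary one, with an electron-rich aryl group placed to participate, whereas the chosen plan opens an unhindered CH2.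
- Comparison: mechanistically both rest on directed epoxidation and SN2 opening. Structurally alternative 1 concerns only the end game and could be grafted onto 14. In step count it is likely longer because of the alkene synthesis.

Alternative 2: Three ring C–C bonds of the arene are cut, leaving terminal alkyne A3 (a propargyl group at C2' in place of the arylmethyl group) and the zerovalent chromium carbene complex A4, (CO)5Cr=C(OCH3)C(CH3)=CH2.
- Forward key step: warming A3 with A4 should insert the alkyne and one CO and close the ring to the 4-methoxyphenol A5, the 4-O-methyl ether of the target. Oxidative decomplexation and demethylation would follow.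
- In its favour: the substitution pattern is fixed by the known preference of terminal alkynes to place their substituent ortho to the new phenol. This is equal to the chosen plan, which buys the pattern in 16. The arene is absent during all earlier oxidations, a point on which it is better.
- Against it: the arene is commercially available with the right pattern, so building it last costs steps. A3 needs a propargyl addition at C2' with the same stereochemical problem as step 13. Stoichiometric chromium, heat, a free tertiary alcohol, two acetates and two alkenes meet in the last C–C bond-forming step, and isopropenyl carbene complexes are among the less robust. An oxidant is still needed to reach the hydroquinone.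
- Comparison: it adds nothing to the ketal problem and is weaker in step economy and safety.

Alternative 3: The C5'–C6' bond is cut. The bicycle is traced to monocyclic 1,3-dioxane A8 with vinyl groups on C4' and C7', the ketal of the C7'-vinyl diol A6 with the α-silyloxy vinyl ketone A7.
- Forward key step: Cl2(PCy3)2Ru=CHPh should join the two vinyl groups to give the bicyclic alkene A9. Selective reduction of C5'=C6' (diimide) would then lead to 12.
- In its favour: a catalytic, operationally simple ruthenium step replaces a large excess of moisture-sensitive low-valent titanium, a point on which it is better. Five-membered ring closure is fast.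
- Against it: ketalisation of a tertiary/secondary diol with a hindered vinyl ketone is unfavourable and invites conjugate addition. C4' becomes a stereocentre of the monocycle, and only the epimer with both vinyl groups syn-axial can cyclise, which is the thermodynamically disfavoured one. The ruthenium alkylidene on either vinyl group can instead reach the C10'=C11' alkene and close a five-membered ring with loss of the side chain. An extra chemoselective reduction is needed.
- Comparison: in the chosen plan C4' is set automatically by the bridging, the titanium alkylidene ignores trisubstituted alkenes, and two rings form in one operation. Alternative 3 forms one ring and needs more steps.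

Key step: step 7

Remark: primed locants run from benzylic C1' to C15', and C20' is the acetoxymethyl carbon on C3'; 1 is used as the pure E isomer.
Remark: in steps 1 and 13 the antipode of the chiral ligand is taken to be the one whose facial preference gives 9'S and 2'R respectively, to be confirmed by Mosher ester analysis of the first batch.

## Route

Step 1
Reactants: 1 geranial; 2 2-methoxypropene
Product: 4 (4S,5E)-4-hydroxy-6,10-dimethylundeca-5,9-dien-2-one, via enol ether adduct 3 (not isolated)
Conditions: Ti(OiPr)4 (cat.), chiral tridentate binaphthyl Schiff base ligand from 2-amino-2'-hydroxy-1,1'-binaphthyl and 3-bromo-5-tert-butylsalicylaldehyde (cat.), 3,5-di-tert-butylsalicylic acid (cat.), neat 2, 0 °C; then aq. citric acid, THF, 0 °C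
Reagents that add atoms: water, O
Why: Mukaiyama-type (ene-like) aldol addition of the enol ether to the aldehyde bound to a chiral tetravalent titanium Lewis acid; attack on the Si face of 1 sets C9' as S. The 2-methoxyallyl unit of 3 is hydrolysed by very weak acid, which should avoid dehydration of the β-hydroxy ketone to the conjugated dienone.

Step 2
Reactants: 4 (4S,5E)-4-hydroxy-6,10-dimethylundeca-5,9-dien-2-one
Product: 5 (4R,6S,7E)-4,8,12-trimethyltrideca-1,7,11-triene-4,6-diol
Conditions: In powder, allyl bromide, THF/H2O (1:1), rt
Reagents that add atoms: allyl bromide, C=CCBr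
Why: Barbier allylation in water; the allylindium species is held by the free C9' hydroxyl in a six-membered chelate with the ketone and delivers allyl along the axial path, anti to the equatorial C9' substituent, giving the 1,3-anti diol (7'R). The near-neutral medium avoids the retro-aldol and dehydration pathways that a basic magnesium alkoxide would open, and allylmagnesium reagents add too fast to respect a chelate.

Step 3
Reactants: 6 ethyl (S)-lactate
Product: 7 ethyl (2S)-2-[(tert-butyldimethylsilyl)oxy]propanoate
Conditions: TBSCl, imidazole, DMF, rt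
Reagents that add atoms: tert-butyldimethylsilyl chloride, CC(C)(C)[Si](C)(C)Cl
Why: Standard silylation of a secondary alcohol; the stereocentre is not touched.

Step 4
Reactants: 7 ethyl (2S)-2-[(tert-butyldimethylsilyl)oxy]propanoate
Product: 8 (2S)-2-[(tert-butyldimethylsilyl)oxy]propanoic acid
Conditions: LiOH, THF/H2O, 0 °C; then aq. HCl to pH 4
Reagents that add atoms: lithium hydroxide, [Li+].[OH-]
Why: Saponification at 0 °C; the secondary silyl ether should survive cold hydroxide and brief mild acidification.

Step 5
Reactants: 5 (4R,6S,7E)-4,8,12-trimethyltrideca-1,7,11-triene-4,6-diol; 8 (2S)-2-[(tert-butyldimethylsilyl)oxy]propanoic acid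
Product: 9 hydroxy ester (C9' O-silyl lactate, free C7' hydroxyl)
Conditions: DCC, DMAP (cat.), CH2Cl2, 0 °C → rt
Reagents that add atoms: none
Why: Steglich esterification; the secondary allylic hydroxyl is acylated and the tertiary C7' hydroxyl is too hindered to compete.

Step 6
Reactants: 9 hydroxy ester
Product: 10 C7' trimethylsilyl ether of the C9' O-silyl lactate (key-step precursor)
Conditions: N-(trimethylsilyl)imidazole, CH2Cl2, rt
Reagents that add atoms: N-(trimethylsilyl)imidazole, C[Si](C)(C)n1ccnc1
Why: Silylation of the tertiary alcohol with a neutral silyl donor; the free hydroxyl would otherwise consume the titanium alkylidene, and the trimethylsilyl ether is the group most easily lost again under weak acid.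

Step 7
Reactants: 10 C7' trimethylsilyl ether of the C9' O-silyl lactate
Product: 12 (1R,3S,5R)-2,8-dioxabicyclo[3.2.1]octane carrying the (1S)-1-(tert-butyldimethylsilyloxy)ethyl group on C4', via oxepene enol ether 11 (not isolated)
Conditions: TiCl4, TMEDA, Zn, PbCl2 (cat.), CH3CHBr2, THF/CH2Cl2, 0 → 65 °C; filtration through basic Al2O3; then PPTS (cat.), CH2Cl2/MeOH, 0 °C → rt
Reagents that add atoms: none
Why: Reduction of TiCl4·TMEDA by Zn/PbCl2 in the presence of CH3CHBr2 gives a titanium ethylidene, which exchanges with the only monosubstituted alkene of 10 by [2+2] addition and cycloreversion, releasing propene and leaving a titanium alkylidene at C5'. This alkylidene adds across the lactate ester carbonyl (oxatitanacyclobutane) and collapses to the C4'=C5' enol ether 11 and a titanium oxo species; the closest known reaction type is the titanium-alkylidene olefinic ester cyclisation to cyclic enol ethers. The oxepene thus closes by intramolecular carbonyl olefination with the new double bond inside a seven-membered ring. PPTS then protonates 11 at C5', and the C4' oxocarbenium ion is captured by the C7' oxygen, whose trimethylsilyl group passes to methanol, in a transannular 5-exo-trig closure that creates the tetrahydrofuran ring and with it the 1,3-dioxane ring. C4' is the only new stereocentre: the C7' oxygen can reach it only from the ring face on which it is held, so 7'R dictates 4'R, and the C9' chain ends equatorial. Chemoselectivity rests on the reluctance of titanium alkylidenes to engage trisubstituted alkenes (a late-metal metathesis catalyst would close a cyclohexene between C5' and C10') and on the presence of a single ester. The weak acid and the labile trimethylsilyl ether should keep the allylic C9'–O bond and the tert-butyldimethylsilyl ether intact, and any epimerisation of the lactate-derived carbon would be harmless because it is oxidised in step 9.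

Step 8
Reactants: 12 silyl-protected bicyclic ketal
Product: 13 (1S)-1-[(1R,3S,5R)-bicyclic ketal-1-yl]ethan-1-ol
Conditions: Bu4NF, THF, 0 °C → rt
Reagents that add atoms: none
Why: Fluoride cleavage of the secondary silyl ether; ketal and alkenes are inert to fluoride.

Step 9
Reactants: 13 bicyclic ketal alcohol
Product: 14 1-[(1R,3S,5R)-bicyclic ketal-1-yl]ethan-1-one (C3' methyl ketone)
Conditions: Dess–Martin periodinane, pyridine, CH2Cl2, 0 °C → rt
Reagents that add atoms: none
Why: Buffered Dess–Martin oxidation of a secondary alcohol; the conditions are non-acidic enough for the ketal and do not touch the alkenes.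

Step 10
Reactants: 14 C3' methyl ketone
Product: 15 1-[(1R,3S,5R)-bicyclic ketal-1-yl]ethenyl trifluoromethanesulfonate
Conditions: KN(SiMe3)2, THF, −78 °C; then PhNTf2, −78 → 0 °C
Reagents that add atoms: N-phenylbis(trifluoromethanesulfonimide), O=S(=O)(N(c1ccccc1)S(=O)(=O)C(F)(F)F)C(F)(F)F
Why: Enol triflate formation; C4' is quaternary, so only the methyl group can be deprotonated and O-sulfonylation gives the C3'=C20' alkene with the leaving group on C3'.

Step 11
Reactants: 16 2,5-dimethoxy-4-methylbenzaldehyde
Product: 17 1,4-dimethoxy-2-(2-methoxyethenyl)-5-methylbenzene (E/Z mixture)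
Conditions: Ph3P(CH2OMe)Cl, KOtBu, THF, 0 °C → rt
Reagents that add atoms: (methoxymethyl)triphenylphosphonium chloride, COC[P+](c1ccccc1)(c1ccccc1)c1ccccc1.[Cl-]
Why: Wittig methoxymethylenation (one-carbon homologation); the alkene geometry is irrelevant because it is hydrolysed next.

Step 12
Reactants: 17 aryl methyl enol ether
Product: 18 (2,5-dimethoxy-4-methylphenyl)acetaldehyde
Conditions: 2 M aq. HCl, THF, 40 °C; used crude
Reagents that add atoms: water, O
Why: Acid hydrolysis of the enol ether; the arylacetaldehyde is prone to self-condensation and is therefore taken on at once.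

Step 13
Reactants: 15 enol triflate; 18 (2,5-dimethoxy-4-methylphenyl)acetaldehyde
Product: 19 (2R)-1-(2,5-dimethoxy-4-methylphenyl)-3-[(1R,3S,5R)-bicyclic ketal-1-yl]but-3-en-2-ol
Conditions: CrCl2, NiCl2 (cat.), chiral oxazoline–sulfonamide ligand, Et3N, THF, rt
Reagents that add atoms: none
Why: Nozaki–Hiyama–Kishi coupling: zerovalent nickel inserts into the C–OTf bond, the alkenyl group passes to trivalent chromium, and the non-basic alkenylchromium adds to the enolisable aldehyde. The sulfonamide ligand on chromium selects the aldehyde face, which should set C2' as R.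

Step 14
Reactants: 19 allylic alcohol
Product: 20 (1R)-2-(2,5-dimethoxy-4-methylphenyl)-1-{(2S)-2-[(1R,3S,5R)-bicyclic ketal-1-yl]oxiran-2-yl}ethan-1-ol
Conditions: VO(acac)2 (cat.), t-BuOOH, CH2Cl2, 0 °C → rt
Reagents that add atoms: tert-butyl hydroperoxide, CC(C)(C)OO
Why: Hydroxyl-directed epoxidation by a vanadium alkyl peroxide bound to the C2' oxygen, so only the allylic C3'=C20' alkene is reached. A(1,2) strain with the large C4' substituent puts the C2' hydrogen next to C4' and C1' anti to the delivery face, which should give the erythro epoxy alcohol (3'S).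

Step 15
Reactants: 20 epoxy alcohol
Product: 21 (2S,3R)-4-(2,5-dimethoxy-4-methylphenyl)-2-[(1R,3S,5R)-bicyclic ketal-1-yl]-2,3-dihydroxybutyl acetate
Conditions: Ti(OiPr)4, AcOH, CH2Cl2, rt
Reagents that add atoms: acetic acid, CC(=O)O
Why: Chelation-assisted oxirane opening: tetravalent titanium bound to the C2' oxygen and the oxirane oxygen activates the distal, unhindered C20' for SN2 attack by acetate. The C3'–O bond is not broken, so C3' keeps its configuration.

Step 16
Reactants: 21 diol monoacetate
Product: 22 (2S,3R)-4-(2,5-dimethoxy-4-methylphenyl)-2-[(1R,3S,5R)-bicyclic ketal-1-yl]-2-hydroxybutane-1,3-diyl diacetate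
Conditions: Ac2O, pyridine, DMAP (cat.), CH2Cl2, 0 °C → rt
Reagents that add atoms: acetic anhydride, CC(=O)OC(C)=O
Why: Acylation of the secondary C2' hydroxyl; the tertiary C3' hydroxyl between two fully substituted carbons should not react. Any acetyl exchange between O20' and O2' in step 15 converges on the same diacetate here.

Step 17
Reactants: 22 diacetate dimethyl ether
Product: 24 target hydroquinone (2'R,3'S,4'R,7'R,9'S,10'E), via benzoquinone 23 (not isolated)
Conditions: (NH4)2Ce(NO3)6, MeCN/H2O, 0 °C; then aq. Na2S2O4, EtOAc
Reagents that add atoms: water, O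
Why: Oxidative demethylation of the 1,4-dimethoxyarene by tetravalent cerium with attack of water gives quinone 23 within minutes at 0 °C. Dithionite in the work-up reduces it to the hydroquinone without base, so acetates, ketal and alkenes should be untouched.

## Compound list

1 | geranial, (2E)-3,7-dimethylocta-2,6-dienal | CC(C)=CCC/C(C)=C/C=O | starting material
2 | 2-methoxypropene | COC(C)=C | starting material
3 | (4S,5E)-2-methoxy-6,10-dimethylundeca-1,5,9-trien-4-ol (not isolated) | C=C(OC)C[C@H](O)/C=C(\C)CCC=C(C)C | intermediate
4 | (4S,5E)-4-hydroxy-6,10-dimethylundeca-5,9-dien-2-one | CC(=O)C[C@H](O)/C=C(\C)CCC=C(C)C | intermediate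
5 | (4R,6S,7E)-4,8,12-trimethyltrideca-1,7,11-triene-4,6-diol | C=CC[C@@](C)(O)C[C@H](O)/C=C(\C)CCC=C(C)C | intermediate
6 | ethyl (S)-lactate | CCOC(=O)[C@H](C)O | starting material
7 | ethyl (2S)-2-[(tert-butyldimethylsilyl)oxy]propanoate | CCOC(=O)[C@H](C)O[Si](C)(C)C(C)(C)C | intermediate
8 | (2S)-2-[(tert-butyldimethylsilyl)oxy]propanoic acid | C[C@H](O[Si](C)(C)C(C)(C)C)C(=O)O | intermediate
9 | (4R,6S,7E)-4-hydroxy-4,8,12-trimethyltrideca-1,7,11-trien-6-yl (2S)-2-[(tert-butyldimethylsilyl)oxy]propanoate | C[C@H](O[Si](C)(C)C(C)(C)C)C(=O)O[C@H](/C=C(\C)CCC=C(C)C)C[C@@](C)(CC=C)O | intermediate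
10 | (4R,6S,7E)-4,8,12-trimethyl-4-[(trimethylsilyl)oxy]trideca-1,7,11-trien-6-yl (2S)-2-[(tert-butyldimethylsilyl)oxy]propanoate | C[C@H](O[Si](C)(C)C(C)(C)C)C(=O)O[C@H](/C=C(\C)CCC=C(C)C)C[C@@](C)(CC=C)O[Si](C)(C)C | intermediate
11 | (2S,4R)-7-[(1S)-1-(tert-butyldimethylsilyloxy)ethyl]-2-[(1E)-2,6-dimethylhepta-1,5-dien-1-yl]-4-methyl-4-(trimethylsilyloxy)-2,3,4,5-tetrahydrooxepine (not isolated) | C[C@H](O[Si](C)(C)C(C)(C)C)C1=CC[C@@](C)(O[Si](C)(C)C)C[C@@H](/C=C(\C)CCC=C(C)C)O1 | intermediate
12 | tert-butyl{(1S)-1-[(1R,3S,5R)-3-[(1E)-2,6-dimethylhepta-1,5-dien-1-yl]-5-methyl-2,8-dioxabicyclo[3.2.1]octan-1-yl]ethoxy}dimethylsilane | C[C@H](O[Si](C)(C)C(C)(C)C)[C@]12CC[C@](C)(C[C@@H](/C=C(\C)CCC=C(C)C)O1)O2 | intermediate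
13 | (1S)-1-[(1R,3S,5R)-3-[(1E)-2,6-dimethylhepta-1,5-dien-1-yl]-5-methyl-2,8-dioxabicyclo[3.2.1]octan-1-yl]ethan-1-ol | C[C@H](O)[C@]12CC[C@](C)(C[C@@H](/C=C(\C)CCC=C(C)C)O1)O2 | intermediate
14 | 1-[(1R,3S,5R)-3-[(1E)-2,6-dimethylhepta-1,5-dien-1-yl]-5-methyl-2,8-dioxabicyclo[3.2.1]octan-1-yl]ethan-1-one | CC(=O)[C@]12CC[C@](C)(C[C@@H](/C=C(\C)CCC=C(C)C)O1)O2 | intermediate
15 | 1-[(1R,3S,5R)-3-[(1E)-2,6-dimethylhepta-1,5-dien-1-yl]-5-methyl-2,8-dioxabicyclo[3.2.1]octan-1-yl]ethenyl trifluoromethanesulfonate | C=C(OS(=O)(=O)C(F)(F)F)[C@]12CC[C@](C)(C[C@@H](/C=C(\C)CCC=C(C)C)O1)O2 | intermediate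
16 | 2,5-dimethoxy-4-methylbenzaldehyde | COc1cc(C)c(OC)cc1C=O | starting material
17 | 1,4-dimethoxy-2-(2-methoxyethenyl)-5-methylbenzene (E/Z mixture) | COC=Cc1cc(OC)c(C)cc1OC | intermediate
18 | (2,5-dimethoxy-4-methylphenyl)acetaldehyde | COc1cc(C)c(OC)cc1CC=O | intermediate
19 | (2R)-1-(2,5-dimethoxy-4-methylphenyl)-3-[(1R,3S,5R)-3-[(1E)-2,6-dimethylhepta-1,5-dien-1-yl]-5-methyl-2,8-dioxabicyclo[3.2.1]octan-1-yl]but-3-en-2-ol | C=C([C@H](O)Cc1cc(OC)c(C)cc1OC)[C@]12CC[C@](C)(C[C@@H](/C=C(\C)CCC=C(C)C)O1)O2 | intermediate
20 | (1R)-2-(2,5-dimethoxy-4-methylphenyl)-1-{(2S)-2-[(1R,3S,5R)-3-[(1E)-2,6-dimethylhepta-1,5-dien-1-yl]-5-methyl-2,8-dioxabicyclo[3.2.1]octan-1-yl]oxiran-2-yl}ethan-1-ol | O[C@H](Cc1cc(OC)c(C)cc1OC)[C@@]3(CO3)[C@]12CC[C@](C)(C[C@@H](/C=C(\C)CCC=C(C)C)O1)O2 | intermediate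
21 | (2S,3R)-4-(2,5-dimethoxy-4-methylphenyl)-2-[(1R,3S,5R)-3-[(1E)-2,6-dimethylhepta-1,5-dien-1-yl]-5-methyl-2,8-dioxabicyclo[3.2.1]octan-1-yl]-2,3-dihydroxybutyl acetate | CC(=O)OC[C@](O)([C@H](O)Cc1cc(OC)c(C)cc1OC)[C@]12CC[C@](C)(C[C@@H](/C=C(\C)CCC=C(C)C)O1)O2 | intermediate
22 | (2S,3R)-4-(2,5-dimethoxy-4-methylphenyl)-2-[(1R,3S,5R)-3-[(1E)-2,6-dimethylhepta-1,5-dien-1-yl]-5-methyl-2,8-dioxabicyclo[3.2.1]octan-1-yl]-2-hydroxybutane-1,3-diyl diacetate | CC(=O)OC[C@](O)([C@@H](Cc1cc(OC)c(C)cc1OC)OC(C)=O)[C@]12CC[C@](C)(C[C@@H](/C=C(\C)CCC=C(C)C)O1)O2 | intermediate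
23 | (2S,3R)-2-[(1R,3S,5R)-3-[(1E)-2,6-dimethylhepta-1,5-dien-1-yl]-5-methyl-2,8-dioxabicyclo[3.2.1]octan-1-yl]-2-hydroxy-4-(4-methyl-3,6-dioxocyclohexa-1,4-dien-1-yl)butane-1,3-diyl diacetate (not isolated) | CC(=O)OC[C@](O)([C@@H](CC1=CC(=O)C(C)=CC1=O)OC(C)=O)[C@]12CC[C@](C)(C[C@@H](/C=C(\C)CCC=C(C)C)O1)O2 | intermediate
24 | (2S,3R)-4-(2,5-dihydroxy-4-methylphenyl)-2-[(1R,3S,5R)-3-[(1E)-2,6-dimethylhepta-1,5-dien-1-yl]-5-methyl-2,8-dioxabicyclo[3.2.1]octan-1-yl]-2-hydroxybutane-1,3-diyl diacetate | CC(=O)OC[C@](O)([C@@H](Cc1cc(O)c(C)cc1O)OC(C)=O)[C@]12CC[C@](C)(C[C@@H](/C=C(\C)CCC=C(C)C)O1)O2 | target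

## Step count and least certain steps

Total: 17 steps. Longest linear sequence: 13 steps (1, 2, 5, 6, 7, 8, 9, 10, 13, 14, 15, 16, 17). Steps 3–4 and 11–12 make the two side fragments.

**Step 7 (key step).**
- Most likely failure: carbonyl ethylidenation of the hindered α-silyloxy ester without ring closure, or incomplete alkylidene exchange at the terminal alkene, leaving acyclic enol ethers. Premature loss of the trimethylsilyl group in the hot titanium mixture and acid-induced ionisation at allylic C9' during ketalisation are further risks.
- Fallback, from 5 back to 14 (bypassing 9–13), built on lactone chemistry. Hydroboration of the terminal alkene of 5 with excess 9-BBN and oxidative work-up should give (4R,6S,7E)-4,8,12-trimethyltrideca-7,11-diene-1,4,6-triol F1. Oxidation of the primary alcohol with TEMPO/PhI(OAc)2 should close the lactol onto the C7' hydroxyl and carry it on to the γ-lactone F2, in which the former terminal carbon is C4'. Addition of 1-ethoxyvinyllithium (two equivalents, −78 °C) should give the hemiketal enol ether F3. Dilute aqueous acid would then hydrolyse the enol ether to the acetyl group and let the C9' hydroxyl close the bicyclic ketal, arriving at 14.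

**Step 2.**
- Most likely failure: poor facial selectivity if the indium chelate is loose (the tertiary centre cannot be corrected later), or slow addition to the ketone.
- Fallback, from 4 back to 5, under reagent control. Et3SiCl/imidazole should give the β-silyloxy ketone F4. An enantiopure B-allyl-10-phenyl-9-borabicyclo[3.3.2]decane (antipode matched to 7'R) should allylate the methyl ketone to the tertiary homoallylic alcohol F5. HF·pyridine would then remove the silyl group to give 5.

**Step 13.**
- Most likely failure: sluggish nickel insertion or chromium transfer at the triflate beside the quaternary ketal carbon, β-alkoxide loss from the alkenylmetal, or insufficient facial control by the ligand at C2'.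
- Fallback, from 15 and 18 back to 19, by oxidation and reduction. Ligand-free coupling (CrCl2, NiCl2 cat., DMF) should give the C2'-epimeric allylic alcohols F6. Dess–Martin oxidation should give the α-methylene ketone F7. Corey–Bakshi–Shibata reduction with the (S)-methyl oxazaborolidine and catecholborane at −78 °C, in which the bulky alkenyl group acts as the large substituent, should give the 2'R alcohol 19.

**Step 14.**
- Most likely failure: erosion of erythro selectivity if the very large C4' substituent distorts the vanadate geometry, and competing oxidation of the allylic alcohol to the enone.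
- Fallback, from 19 back to 20, by catalyst control: Ti(OiPr)4, D-(−)-diisopropyl tartrate and t-BuOOH at −20 °C. For the 2'R carbinol this tartrate is the matched, fast-reacting case and delivers oxygen to the same face, and any 2'S material would be left behind.

**Step 15.**
- Most likely failure: slow attack at the neopentyl-type CH2, Lewis-acid-induced rearrangement of the oxirane, or transesterification by the titanium alkoxide.
- Fallback, from 20 back to 22, with the order reversed. Ac2O/pyridine should first give the epoxy acetate F8. CsOAc/AcOH with 18-crown-6 in DMF at 60 °C should then open the oxirane at C20' by plain SN2 without a Lewis acid, giving 22 directly.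

## Further compounds

F1 | step 7 | (4R,6S,7E)-4,8,12-trimethyltrideca-7,11-diene-1,4,6-triol | OCCC[C@@](C)(O)C[C@H](O)/C=C(\C)CCC=C(C)C
F2 | step 7 | (5R)-5-[(2S,3E)-2-hydroxy-4,8-dimethylnona-3,7-dien-1-yl]-5-methyloxolan-2-one | C[C@]1(C[C@H](O)/C=C(\C)CCC=C(C)C)CCC(=O)O1
F3 | step 7 | (5R)-2-(1-ethoxyethenyl)-5-[(2S,3E)-2-hydroxy-4,8-dimethylnona-3,7-dien-1-yl]-5-methyloxolan-2-ol (anomers, not isolated) | C=C(OCC)C1(O)CC[C@](C)(C[C@H](O)/C=C(\C)CCC=C(C)C)O1
F4 | step 2 | (4S,5E)-6,10-dimethyl-4-[(triethylsilyl)oxy]undeca-5,9-dien-2-one | CC(=O)C[C@H](O[Si](CC)(CC)CC)/C=C(\C)CCC=C(C)C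
F5 | step 2 | (4R,6S,7E)-4,8,12-trimethyl-6-[(triethylsilyl)oxy]trideca-1,7,11-trien-4-ol | C=CC[C@@](C)(O)C[C@H](O[Si](CC)(CC)CC)/C=C(\C)CCC=C(C)C
F6 | step 13 | 1-(2,5-dimethoxy-4-methylphenyl)-3-[(1R,3S,5R)-3-[(1E)-2,6-dimethylhepta-1,5-dien-1-yl]-5-methyl-2,8-dioxabicyclo[3.2.1]octan-1-yl]but-3-en-2-ol (C2' epimers) | C=C(C(O)Cc1cc(OC)c(C)cc1OC)[C@]12CC[C@](C)(C[C@@H](/C=C(\C)CCC=C(C)C)O1)O2
F7 | step 13 | 1-(2,5-dimethoxy-4-methylphenyl)-3-[(1R,3S,5R)-3-[(1E)-2,6-dimethylhepta-1,5-dien-1-yl]-5-methyl-2,8-dioxabicyclo[3.2.1]octan-1-yl]but-3-en-2-one | C=C(C(=O)Cc1cc(OC)c(C)cc1OC)[C@]12CC[C@](C)(C[C@@H](/C=C(\C)CCC=C(C)C)O1)O2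
F0 | step 14 | none | none
F8 | step 15 | (1R)-2-(2,5-dimethoxy-4-methylphenyl)-1-{(2S)-2-[(1R,3S,5R)-3-[(1E)-2,6-dimethylhepta-1,5-dien-1-yl]-5-methyl-2,8-dioxabicyclo[3.2.1]octan-1-yl]oxiran-2-yl}ethyl acetate | CC(=O)O[C@H](Cc1cc(OC)c(C)cc1OC)[C@@]3(CO3)[C@]12CC[C@](C)(C[C@@H](/C=C(\C)CCC=C(C)C)O1)O2
A1 | alternative 1 | (2Z)-4-(2,5-dimethoxy-4-methylphenyl)-2-[(1R,3S,5R)-3-[(1E)-2,6-dimethylhepta-1,5-dien-1-yl]-5-methyl-2,8-dioxabicyclo[3.2.1]octan-1-yl]but-2-en-1-ol | OC/C(=C/Cc1cc(OC)c(C)cc1OC)[C@]12CC[C@](C)(C[C@@H](/C=C(\C)CCC=C(C)C)O1)O2
A2 | alternative 1 | 2,3-epoxy alcohol (C20' hydroxyl, C2'–C3' oxirane) of the complete skeleton | OC[C@@]3(O[C@H]3Cc1cc(OC)c(C)cc1OC)[C@]12CC[C@](C)(C[C@@H](/C=C(\C)CCC=C(C)C)O1)O2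
A3 | alternative 2 | terminal alkyne: target with a prop-2-ynyl group on C2' in place of the arylmethyl group | CC(=O)OC[C@](O)([C@@H](CC#C)OC(C)=O)[C@]12CC[C@](C)(C[C@@H](/C=C(\C)CCC=C(C)C)O1)O2
A4 | alternative 2 | pentacarbonyl[methoxy(prop-1-en-2-yl)methylidene]chromium | COC(C(C)=C)=[Cr](=C=O)(=C=O)(=C=O)(=C=O)=C=O
A5 | alternative 2 | 4-O-methyl ether of the target | CC(=O)OC[C@](O)([C@@H](Cc1cc(OC)c(C)cc1O)OC(C)=O)[C@]12CC[C@](C)(C[C@@H](/C=C(\C)CCC=C(C)C)O1)O2
A6 | alternative 3 | (6E)-3,7,11-trimethyldodeca-1,6,10-triene-3,5-diol, C7'-vinyl analogue of 5 with the same spatial arrangement at C7' and C9' | C=C[C@@](C)(O)C[C@H](O)/C=C(\C)CCC=C(C)C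
A7 | alternative 3 | (4S)-4-[(tert-butyldimethylsilyl)oxy]pent-1-en-3-one | C=CC(=O)[C@H](C)O[Si](C)(C)C(C)(C)C
A8 | alternative 3 | 2,4-divinyl-1,3-dioxane ketal of A6 with A7 (vinyl groups on C4' and C7' syn-axial) | C[C@H](O[Si](C)(C)C(C)(C)C)[C@@]1(C=C)O[C@](C)(C=C)C[C@@H](/C=C(\C)CCC=C(C)C)O1
A9 | alternative 3 | 2,8-dioxabicyclo[3.2.1]oct-6-ene with the C9' alkenyl chain and the silylated C3' carbinol | C[C@H](O[Si](C)(C)C(C)(C)C)[C@]12C=C[C@](C)(C[C@@H](/C=C(\C)CCC=C(C)C)O1)O2
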